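**Plan**

- Retrosynthesis: the esters and free hydroxyls are adjusted last, from a C6 aryl ether, a C1/C2 acetonide and a carboxyl at C7. The ring is then cut at C1–C6.
- Enabling feature: with C7 as a carboxyl, C7(=O)–C1–C6–C5=C4 is a γ,δ-unsaturated acid inside the cyclohex-4-ene, the retron of a [3,3] shift. Undoing it puts an ester oxygen on C4 and gives a six-membered lactone (O–C7–C1–C2–C3–C4) whose C4 carries an (E)-2-aryloxyvinyl group (C5=C6).
- That lactone is a D-mannono-1,5-lactone. Forward order: pyranoside, C6 aldehyde, (E)-vinyl iodide, lactone, aryl enol ether, ring contraction to the carbocycle, then reduction and acylations. The lactone C–O bond, absent from the target, steers the closure and is cleaved in the same step.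
- Stereochemistry: C2 and C3 are C3 and C4 of D-mannose. C1 and C6 arise in the rearrangement by chirality transfer from sugar C5 through an enforced boat, the ring-locked ketene acetal and the E enol ether. Sugar C2 is erased on enolisation.

Key step: step 8

Remark: target locants are used throughout (C1 quaternary carbinol, C2 OAc, C3 OBz, C4=C5, C6 CHOH, C7 exocyclic CH2). Carbons 1–7 of the sugar-derived lactone become C7, C1, C2, C3, C4, C5, C6. Phenyl 1-thio-α-D-mannopyranoside is taken as purchasable.

**Route**

Step 1
Reactants: 1 phenyl 1-thio-α-D-mannopyranoside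
Product: 3 phenyl 2,3-O-isopropylidene-1-thio-α-D-mannopyranoside, via diacetonide 2 (not isolated)
Conditions: Me2C(OMe)2, TsOH·H2O (cat.), acetone, rt; then H2O, rt until the 4,6-acetal is cleaved; Et3N quench
Reagents that add atoms: 2,2-dimethoxypropane, COC(C)(C)OC
Why: Acid-catalysed transacetalisation should give the 2,3:4,6-diacetonide, whose 4,6-dioxane acetal hydrolyses much faster than the cis-fused 2,3-dioxolane, so controlled addition of water should leave the 2,3-acetonide (acetal formation and selective acetal hydrolysis).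

Step 2
Reactants: 3 phenyl 2,3-O-isopropylidene-1-thio-α-D-mannopyranoside
Product: 4 phenyl 2,3-O-isopropylidene-1-thio-α-D-manno-hexodialdo-1,5-pyranoside (C6 aldehyde; O4 free)
Conditions: TEMPO (0.2 equiv), PhI(OAc)2 (1.2 equiv), dry CH2Cl2, rt
Reagents that add atoms: none
Why: The nitroxyl-catalysed oxidation (TEMPO/PhI(OAc)2) is selective for the primary over the secondary hydroxyl, stops at the aldehyde in the absence of water and is routinely tolerated by thioglycosides.

Step 3
Reactants: 4 C6 aldehyde
Product: 5 phenyl (E)-6,7-dideoxy-7-iodo-2,3-O-isopropylidene-1-thio-α-D-manno-hept-6-enopyranoside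
Conditions: CrCl2 (8 equiv), CHI3 (3 equiv), THF/1,4-dioxane, 0 °C to rt
Reagents that add atoms: iodoform, IC(I)I
Why: The Takai iodo-olefination (gem-dichromium reagent from CHI3 and CrCl2) converts aldehydes into (E)-vinyl iodides under non-basic conditions that tolerate the free hydroxyl and should not epimerise C5; the E geometry needed later is set here.

Step 4
Reactants: 5 (E)-vinyl iodide
Product: 6 phenyl (E)-6,7-dideoxy-7-iodo-2,3-O-isopropylidene-4-O-pivaloyl-1-thio-α-D-manno-hept-6-enopyranoside
Conditions: PivCl (2 equiv), pyridine, DMAP (0.2 equiv), CH2Cl2, 0 to 40 °C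
Reagents that add atoms: pivaloyl chloride, CC(C)(C)C(Cl)=O
Why: DMAP-catalysed acylation of the only free hydroxyl blocks O4 so that later only the 1,5-lactone can exist; the pivalate has no α-hydrogen and resists phenoxide and amide bases.

Step 5
Reactants: 6 4-O-pivaloyl thioglycoside
Product: 7 (E)-6,7-dideoxy-7-iodo-2,3-O-isopropylidene-4-O-pivaloyl-D-manno-hept-6-enopyranose (lactol; both anomers)
Conditions: NBS (1.5 equiv), NaHCO3, acetone/H2O (9:1), −15 to 0 °C
Reagents that add atoms: water, O
Why: Halonium-promoted hydrolysis of the thioglycoside (bromosulfonium ion, oxocarbenium ion, capture by water) should free the anomeric hydroxyl under buffered conditions that leave the acetonide, pivalate and vinyl iodide untouched.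

Step 6
Reactants: 7 lactol
Product: 8 (E)-6,7-dideoxy-7-iodo-2,3-O-isopropylidene-4-O-pivaloyl-D-manno-hept-6-enono-1,5-lactone
Conditions: nPr4NRuO4 (5 mol%), N-methylmorpholine N-oxide (1.5 equiv), 4 Å molecular sieves, CH2Cl2, rt
Reagents that add atoms: none
Why: Ley–Griffith oxidation converts lactols into lactones under neutral conditions; with O4 acylated the 1,5-lactone cannot isomerise to the 1,4-lactone.

Step 7
Reactants: 8 vinyl iodide lactone
Product: 9 the same lactone carrying an (E)-2-(4-methoxyphenoxy)vinyl group at its C5 (target C4)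
Conditions: 4-methoxyphenol (1.5 equiv), CuI (10 mol%), N,N-dimethylglycine hydrochloride (30 mol%), Cs2CO3 (2 equiv), 1,4-dioxane, 60 °C
Reagents that add atoms: 4-methoxyphenol, COc1ccc(O)cc1
Why: The copper-catalysed Ullmann-type C–O coupling of vinyl iodides with phenols proceeds with retention of alkene geometry, and a phenoxide (unlike an alkoxide) is too poor a nucleophile to open the lactone or exchange the pivalate, which is why an aryl enol ether is made.

Step 8
Reactants: 9 aryl enol ether lactone
Product: 12 cyclohex-4-ene-1-carboxylic acid with C1/C2 acetonide; C3 pivalate; C6 4-methoxyphenyl ether (target configuration at C1; C2; C3; C6), via silyl ketene acetal 10 (not isolated), via silyl ester 11 (not isolated)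
Conditions: Me3SiCl/Et3N (premixed, 4 equiv), then LiN(SiMe3)2 (1.5 equiv), THF, −78 °C; warm to rt, then toluene, 80 °C; aqueous citrate buffer (pH 4) work-up
Reagents that add atoms: trimethylsilyl chloride, C[Si](C)(C)Cl (its silicon stays only in 10 and 11)
Why: LiN(SiMe3)2 removes the only α-hydrogen of the lactone (at target C1) in the presence of Me3SiCl, so the enolate is trapped at once as the ring-locked silyl ketene acetal, which on warming undergoes a concerted suprafacial [3,3] shift in which C1 bonds to the aryloxy-bearing vinyl terminus C6 while the allylic lactone C–O bond at C4 breaks, giving the silyl ester and, after hydrolysis, the acid. The closest known reaction type is the Ireland–Claisen (ester-enolate Claisen) ring contraction of 6-alkenyl δ-lactones and 6-alkenyl-1,4-dioxan-2-ones, together with ester-enolate Claisen shifts onto enol-ether termini as in glycal esters. The six-membered carbocycle closes by this pericyclic ring contraction: the six reacting atoms and the two-carbon bridge C2–C3 form a bicyclo[2.2.2]octane-like array, so only a boat transition state is possible and the new ring alkene C4=C5 is necessarily cis. C1 is controlled by the ketene acetal geometry, fixed by the lactone ring, and by the configuration of the former sugar C5 (destroyed in the step), which holds the vinyl group over one face only, so that the carboxyl ends up trans and the C1 oxygen cis to the C2 oxygen. C6 is controlled by the E geometry of the enol ether, which in the boat points the aryloxy group toward the breaking lactone bridge, so it ends up cis to the carboxyl and trans to the C1 oxygen. The step needs enolisation without β-elimination of the C2 oxygen, which is secured by the cis-fused dioxolane holding that C–O bond in the plane of the enolate and by the internal silyl quench; the pivalate has no α-hydrogen.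

Step 9
Reactants: 12 cyclohexene acid
Product: 13 C3,C7-diol (C1 hydroxymethyl; C3–OH; C1/C2 acetonide; C6 aryl ether)
Conditions: LiAlH4 (5 equiv), THF, 0 °C to reflux; aqueous work-up
Reagents that add atoms: none
Why: LiAlH4 reduction should convert the hindered α-alkoxy carboxylic acid into the primary alcohol and at the same time cleave the pivalate reductively, exposing exactly the two hydroxyls that carry benzoates in the target.

Step 10
Reactants: 13 C3,C7-diol
Product: 14 C3,C7-dibenzoate (C1/C2 acetonide; C6 aryl ether)
Conditions: BzCl (3 equiv), pyridine, DMAP (0.1 equiv), CH2Cl2, 0 °C to rt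
Reagents that add atoms: benzoyl chloride, O=C(Cl)c1ccccc1
Why: DMAP-catalysed benzoylation acylates the primary and the allylic secondary hydroxyl, the only free hydroxyls present.

Step 11
Reactants: 14 dibenzoate acetonide
Product: 15 C1,C2-diol (C3 and C7 benzoates; C6 aryl ether)
Conditions: AcOH/H2O (4:1), 55 °C
Reagents that add atoms: none
Why: Acid-catalysed acetal hydrolysis should remove the isopropylidene group while benzoates and the aryl ether are stable to aqueous acetic acid, and the trans relationship of O2 and O3 disfavours benzoate migration.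

Step 12
Reactants: 15 C1,C2-diol
Product: 16 C2 acetate (C1–OH free; C6 aryl ether)
Conditions: Ac2O (1.5 equiv), pyridine, DMAP (5 mol%), CH2Cl2, 0 °C
Reagents that add atoms: acetic anhydride, CC(=O)OC(C)=O
Why: Acetylation should discriminate the secondary C2 hydroxyl from the tertiary C1 hydroxyl on steric grounds while the C6 oxygen is still masked as the aryl ether.

Step 13
Reactants: 16 C2 acetate aryl ether
Product: 17 target, [(1R,2S,3R,6S)-2-acetoxy-3-benzoyloxy-1,6-dihydroxycyclohex-4-en-1-yl]methyl benzoate
Conditions: (NH4)2Ce(NO3)6 (2.5 equiv), MeCN/H2O (4:1), 0 °C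
Reagents that add atoms: none
Why: Oxidative dearylation of the 4-methoxyphenyl ether (arene radical cation, ipso attack of water, loss of the alcohol and benzoquinone) should free the C6 hydroxyl without touching the esters, the alkene or the C6 configuration.

**Compound list**

1 | phenyl 1-thio-α-D-mannopyranoside | c1ccccc1S[C@@H]1[C@@H](O)[C@@H](O)[C@H](O)[C@@H](CO)O1 | starting material
2 | phenyl 2,3:4,6-di-O-isopropylidene-1-thio-α-D-mannopyranoside | c1ccccc1S[C@@H]1[C@H]2OC(C)(C)O[C@H]2[C@@H]3OC(C)(C)OC[C@H]3O1 | intermediate (not isolated)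
3 | phenyl 2,3-O-isopropylidene-1-thio-α-D-mannopyranoside | c1ccccc1S[C@@H]1[C@H]2OC(C)(C)O[C@H]2[C@H](O)[C@@H](CO)O1 | intermediate
4 | phenyl 2,3-O-isopropylidene-1-thio-α-D-manno-hexodialdo-1,5-pyranoside | c1ccccc1S[C@@H]1[C@H]2OC(C)(C)O[C@H]2[C@H](O)[C@@H](C=O)O1 | intermediate
5 | phenyl (E)-6,7-dideoxy-7-iodo-2,3-O-isopropylidene-1-thio-α-D-manno-hept-6-enopyranoside | c1ccccc1S[C@@H]1[C@H]2OC(C)(C)O[C@H]2[C@H](O)[C@@H](/C=C/I)O1 | intermediate
6 | 4-O-pivaloyl derivative of 5 | c1ccccc1S[C@@H]1[C@H]2OC(C)(C)O[C@H]2[C@H](OC(=O)C(C)(C)C)[C@@H](/C=C/I)O1 | intermediate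
7 | (E)-6,7-dideoxy-7-iodo-2,3-O-isopropylidene-4-O-pivaloyl-D-manno-hept-6-enopyranose (anomeric mixture) | OC1[C@H]2OC(C)(C)O[C@H]2[C@H](OC(=O)C(C)(C)C)[C@@H](/C=C/I)O1 | intermediate
8 | (E)-6,7-dideoxy-7-iodo-2,3-O-isopropylidene-4-O-pivaloyl-D-manno-hept-6-enono-1,5-lactone | O=C1[C@H]2OC(C)(C)O[C@H]2[C@H](OC(=O)C(C)(C)C)[C@@H](/C=C/I)O1 | intermediate
9 | (E)-6-deoxy-2,3-O-isopropylidene-7-O-(4-methoxyphenyl)-4-O-pivaloyl-D-manno-hept-6-enono-1,5-lactone (aryl enol ether) | O=C1[C@H]2OC(C)(C)O[C@H]2[C@H](OC(=O)C(C)(C)C)[C@@H](/C=C/Oc3ccc(OC)cc3)O1 | intermediate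
10 | trimethylsilyl ketene acetal of lactone 9 | C[Si](C)(C)OC1=C2OC(C)(C)O[C@H]2[C@H](OC(=O)C(C)(C)C)[C@@H](/C=C/Oc3ccc(OC)cc3)O1 | intermediate (not isolated)
11 | trimethylsilyl ester of acid 12 | CC1(C)O[C@H]2[C@H](OC(=O)C(C)(C)C)C=C[C@H](Oc3ccc(OC)cc3)[C@@]2(C(=O)O[Si](C)(C)C)O1 | intermediate (not isolated)
12 | 1,2-O-isopropylidene-1,2-dihydroxy-6-(4-methoxyphenoxy)-3-pivaloyloxycyclohex-4-ene-1-carboxylic acid (C1–O/C2–O cis; C3–O trans to C2–O; C6–O trans to C1–O) | CC1(C)O[C@H]2[C@H](OC(=O)C(C)(C)C)C=C[C@H](Oc3ccc(OC)cc3)[C@@]2(C(=O)O)O1 | intermediate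
13 | C1-hydroxymethyl C3-hydroxy analogue (C1/C2 acetonide; C6 4-methoxyphenyl ether) | CC1(C)O[C@H]2[C@H](O)C=C[C@H](Oc3ccc(OC)cc3)[C@@]2(CO)O1 | intermediate
14 | C3,C7-dibenzoate of 13 | CC1(C)O[C@H]2[C@H](OC(=O)c3ccccc3)C=C[C@H](Oc3ccc(OC)cc3)[C@@]2(COC(=O)c3ccccc3)O1 | intermediate
15 | C1,C2-diol with C3 and C7 benzoates and C6 4-methoxyphenyl ether | O[C@H]1[C@H](OC(=O)c2ccccc2)C=C[C@H](Oc2ccc(OC)cc2)[C@]1(O)COC(=O)c1ccccc1 | intermediate
16 | C2 acetate of 15 | CC(=O)O[C@H]1[C@H](OC(=O)c2ccccc2)C=C[C@H](Oc2ccc(OC)cc2)[C@]1(O)COC(=O)c1ccccc1 | intermediate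
17 | [(1R,2S,3R,6S)-2-acetoxy-3-benzoyloxy-1,6-dihydroxycyclohex-4-en-1-yl]methyl benzoate | CC(=O)O[C@H]1[C@H](OC(=O)c2ccccc2)C=C[C@H](O)[C@]1(O)COC(=O)c1ccccc1 | target

**Summary**

Total step count: 13. Longest linear sequence: 13 steps (fully linear from 1).

Steps most likely to fail:

Step 8. The C2 oxygen may be lost by β-elimination from the metal enolate before it is silylated, or the ketene acetal may decompose if the strained boat is reached only slowly. The fallback sets out from 9 and replaces the metal enolate by soft enolisation (boron-mediated ester-enolate Claisen). Dicyclohexylboron triflate and Et3N in CH2Cl2 at −78 °C should give the boron ketene acetal F1 without a free enolate ever being formed. Boron ketene acetals of α-alkoxy esters rearrange below room temperature, here to the acyloxyborane F2, and aqueous work-up returns to the route at acid 12.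

Step 7. The lactone may be opened or suffer elimination under carbonate and phenoxide at 60 °C, or the alkene geometry may erode. The fallback sets out from 8 and forms the same C–O bond oxidatively near neutrality. Miyaura borylation (B2pin2, PdCl2(dppf), KOAc, 1,4-dioxane, 60 °C) should give the (E)-alkenyl boronate F3. Chan–Evans–Lam coupling with 4-methoxyphenol (Cu(OAc)2, pyridine, 4 Å sieves, CH2Cl2, air, rt) then proceeds with retention and returns to the route at 9.

Step 11. The C3 benzoate may migrate to the freed C2 hydroxyl, or the allylic benzoate may solvolyse under the acid needed to open a dioxolane on a tertiary oxygen. The fallback sets out from 13, which carries no esters, and hydrolyses the acetonide first (aqueous CF3CO2H, 0 °C) to the tetraol F4. The primary C7 hydroxyl and the allylic C3 hydroxyl are then benzoylated selectively (BzCl 2.1 equiv, pyridine/CH2Cl2, −40 °C). The C2 hydroxyl next to the quaternary C1 and the tertiary C1 hydroxyl are expected to stay free on steric grounds, which returns to the route at 15.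

Further compounds
F1 | step 8 | dicyclohexylboron ketene acetal of lactone 9 | C1CCCCC1B(C1CCCCC1)OC1=C2OC(C)(C)O[C@H]2[C@H](OC(=O)C(C)(C)C)[C@@H](/C=C/Oc3ccc(OC)cc3)O1
F2 | step 8 | dicyclohexylboryl ester of acid 12 | CC1(C)O[C@H]2[C@H](OC(=O)C(C)(C)C)C=C[C@H](Oc3ccc(OC)cc3)[C@@]2(C(=O)OB(C3CCCCC3)C3CCCCC3)O1
F3 | step 7 | (E)-alkenyl pinacol boronate corresponding to vinyl iodide 8 | O=C1[C@H]2OC(C)(C)O[C@H]2[C@H](OC(=O)C(C)(C)C)[C@@H](/C=C/B3OC(C)(C)C(C)(C)O3)O1
F4 | step 11 | 1-hydroxymethyl-6-(4-methoxyphenoxy)cyclohex-4-ene-1,2,3-triol (target configuration) | O[C@H]1[C@H](O)C=C[C@H](Oc2ccc(OC)cc2)[C@]1(O)CO
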